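Remark on the chemistry (assumption): the (R)-configured binaphthyl phosphoric acid is taken to steer allyl transfer from the boronate to the Re face of an aldehyde and its (S)-enantiomer to the Si face. The chain is numbered C1 (carbon bearing ring A) to C7 (carbon bonded to ring B) in every compound.

Structural features

The target is a 1,7-diarylheptanoid in which C1 and C5 are bridged by oxygen to an oxane ring. C1 carries ring A (3,4-dihydroxy-5-methoxyphenyl), C3 a free hydroxyl, and C5 a two-carbon arm (C6–C7) ending on ring B (4-hydroxy-3-methoxyphenyl). The stereocentres C1 (S), C3 (R) and C5 (S) are 1,3,5-related on the ring and all cis, so every substituent is equatorial in one chair. In the open chain this means a 1,3-anti relationship between the C1 and C3 oxygens. The fragile parts are the C1–O ring bond, a benzylic ether on a very electron-rich arene that acid, hydride-abstracting oxidants or prolonged hydrogenolysis can break, and the air-sensitive catechol of ring A, which has to be unveiled last under neutral conditions. There is no quaternary centre and no pair of adjacent stereocentres. The real difficulty is to set C5 cis to C1 and C3 while building the C5–C6–C7 arm, and to join the sp3 carbon C7 to ring B. The key step uses the fact that C5 is an ether carbon bearing a CH2–C unit: a terminal C5=C6 alkene placed five atoms from the C1 hydroxyl, plus one molecule of CO, maps onto O–C5, C6 and C7, so ring closure and chain extension happen together and the equatorial preferences at C1 and C3 dictate C5.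

Logic of the disconnections

20 to 19: the four O–CH2Ph bonds are cut. One protecting group type on the three phenols and on the C3 oxygen allows a single neutral deprotection at the very end and keeps the catechol masked throughout. The forward step must remove an aliphatic benzyl ether without hydrogenolysing the benzylic C1–O ring bond.

19 to 15 and 17: the C7–aryl bond to ring B is cut. This sp3–sp2 bond is the only skeletal bond of the arm that the key step does not make, and cutting it separates ring B as a simple aryl bromide. The forward step needs C7 as a nucleophile (18) that forms without disturbing the γ-oxygen at C5 and couples faster than it undergoes β-hydride elimination. 17 comes from 16 by cutting one O–CH2Ph bond.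

15 to 14 to 13: no skeletal bond is cut; C7–I is traced to C7–OH and then to the ester carbon. This leads C7 back to the carbonyl carbon that the key step installs. The reduction must be fast and cold so that the β-alkoxy ester does not open.

13 to 12: O–C5 and C6–C7 are cut, which removes the ring, the C5 stereocentre and one carbon (CO), leaving an acyclic hydroxy alkene with two stereocentres. The forward step requires a free C1 hydroxyl, a masked C3 oxygen, the 1,3-anti arrangement of the two oxygens, 6-exo regioselectivity, and control of the acid set free on reoxidation. The C3 benzyl ether is kept in 12 because it is inert to the acidic, oxidising medium and leaves in the final step.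

12 to 11 to 10: the O–Si bond at C1 and the O–CH2Ph bond at C3 are traced back. The two oxygens are told apart by order of events: each is protected while it is the only hydroxyl present. The silyl group must stay on C1 under the basic benzylation, which is why a triisopropylsilyl group is used instead of a smaller, migration-prone one.

10 to 8 and 3: C3–C4 is cut. C4–C6 with the terminal alkene arrive in one step from 3 and the C3 stereocentre is created. The forward step must give 3R (anti to the C1 oxygen); a non-chelating β-silyloxy aldehyde cannot be relied on for that, so the facial choice is handed to a chiral catalyst.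

8 to 6 to 5: the C3 aldehyde is traced to a vinyl group and the O–Si bond to the free alcohol. The first allyl group thus serves as a masked C2–C3 aldehyde. The cleavage must spare ring A and the benzyl ethers, so osmium/periodate is preferred to ozone, and the β-silyloxy aldehyde must be used at once.

5 to 2 and 3: C1–C2 is cut. The aryl aldehyde and the allyl boronate are simple, and the C1 stereocentre (S) is set by catalyst control.

2 to 1: two O–CH2Ph bonds are cut, leading to the commercial aldehyde.

Other disconnections considered

Alternative 1:
- **Cut:** C4–C5 and C2–C3, so that C1–C6 come from three two-carbon aldehydes.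
- **Forward key step:** 2-deoxy-D-ribose 5-phosphate aldolase would add two molecules of acetaldehyde A3 in sequence to chloroacetaldehyde A2. The second aldol product closes to the lactol (4R,6S)-6-(chloromethyl)oxane-2,4-diol A1, whose ring holds C1–C5 and whose chloromethyl carbon is C6.
- **In favour:** two C–C bonds, two carbinol centres and the oxane skeleton arise in water from commodity aldehydes, with no protecting group and enzyme-level enantiocontrol. On these counts A1 is better than the chosen route, which needs seven steps to reach 12.
- **Against, structure:** in A1 the hydroxyl and the chloromethyl arm are trans on the ring (the enzyme makes the 3,5-syn diol), whereas the target needs the C3 oxygen cis to the C5 arm. Mapped onto the target, C3 is correct and C5 is epimeric. The centre to invert is therefore the one bearing the ring oxygen: the lactol would have to be opened, the C5 hydroxyl activated and the ring re-closed by SN2 attack of a C1 oxygen, with C1 set by a separate asymmetric step. Inverting C3 instead would lead to the enantiomer of the target.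
- **Against, further work:** ring A must still be attached at the anomeric carbon C1, and ring B joined by substitution of a β-alkoxy primary chloride, which is sluggish. A2 is a toxic alkylating agent.
- **Comparison:** mechanistically the enzyme fixes C3 and C5 under catalyst control but leaves C1 open, while the chosen plan sets C5 last from two centres already in place. Once the correction at C5 is counted, step economy is probably equal at best.

Alternative 2:
- **Cut:** C2–C3 and C3–C4. The chain is assembled from a C3 linchpin, tert-butyl(1,3-dithian-2-yl)dimethylsilane A7, and two epoxides: (2R)-2-[3,4-bis(benzyloxy)-5-methoxyphenyl]oxirane A5 (C1–C2 with ring A) and (2R)-2-{2-[4-(benzyloxy)-3-methoxyphenyl]ethyl}oxirane A6 (C4–C7 with ring B).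
- **Forward key step:** lithiated A7 opens A5 at its CH2 group. A polar phosphoramide cosolvent then triggers the 1,4-shift of silicon from carbon to the C1 oxygen (Brook rearrangement), and the relayed dithiane anion opens A6. The product is the open-chain C1 silyl ether and C5 alcohol A4, with C3 masked as a dithiane; no ring is closed.
- **In favour:** this is the most convergent of the plans, both aryl ends arrive complete, and two C–C bonds form in one flask, which equals the chosen key step. In convergence and in longest linear sequence it should be better than the chosen plan. The later C3 ketone can be reduced to the equatorial alcohol by axial hydride attack.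
- **Against:**
  - A4 carries C5 as R while the target needs S, so the ring can only be closed with inversion at C5 (sulfonate, desilylation, attack of the C1 oxygen). Elimination competes there, and an acid-mediated closure at benzylic C1 would give the wrong C5.
  - A5 bears a very electron-rich ring and is prone to Meinwald rearrangement and to attack at its benzylic carbon.
  - Both epoxides must be made enantiopure, typically by resolution with loss of half the material.
  - Unmasking the dithiane needs thiophilic or oxidising reagents next to two electron-rich arenes.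
  - The cosolvent is a carcinogen.
- **Comparison:** C1 and C5 are bought separately and C3 comes from a late reduction, whereas the chosen plan derives C5 from C1 and C3 in the ring-forming step. About six operations follow A4, so the total count is not lower although the linear sequence is shorter.

Alternative 3:
- **Cut:** C5–C6, on an oxane that already holds C1, C3 and the ring oxygen. Ring B arrives as an arylethynyl(dimethyl)silyl group tethered to the C3 oxygen of the anomeric C5 phenyl selenide A9.
- **Forward key step:** a tin hydride and an azo initiator would turn the selenide into the C5 α-oxygen radical, which attacks the silicon-bearing alkyne carbon in a 6-exo-dig mode. Hydrogen transfer to the vinyl radical gives the cis-fused bicyclic siloxane A8 with an exocyclic styrene of mixed geometry. The siloxane ring is auxiliary and is removed later by protodesilylation.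
- **In favour:** the tether delivers C6 to the face of the C3 oxygen, so the cis C3/C5 relationship is enforced by connectivity. C6, C7 and ring B come in one step. The mixed alkene geometry is irrelevant because the alkene is hydrogenated in the operation that removes the benzyl groups. The endgame after A8 (two steps) is shorter than the four steps that follow 13; on this point the alternative is better.
- **Against:**
  - The C3 oxygen can reach C5 only when both are axial. Since the C1 aryl group is cis to both, the reacting conformer must place the aryl group axial too or twist, which invites simple reduction of the C5 radical.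
  - The oxane ring, C1 and C3 must first be built by other chemistry, so the key step closes no ring of the target.
  - The tether must be prepared from a ring B alkyne.
  - Tin and selenium residues are toxic and hard to remove.
- **Comparison:** a kinetically controlled radical closure through an all-axial arrangement is less forgiving than the polar, chair-like oxypalladation that leads directly to the all-equatorial oxane. The structural overlap with the target is smaller (one skeletal bond, no target ring), and the overall step count would be about equal.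

Key step: step 8

Step 1
Reactants: 1 3,4-dihydroxy-5-methoxybenzaldehyde (5-hydroxyvanillin)
Product: 2 3,4-bis(benzyloxy)-5-methoxybenzaldehyde
Conditions: BnBr (2.4 equiv), K2CO3 (3 equiv), DMF, 60 °C
Reagents that add atoms: benzyl bromide, BrCc1ccccc1
Why: Williamson ether synthesis; both phenoxides are alkylated under mild base and the aldehyde is untouched, so the catechol is masked by groups that survive every later step and leave by hydrogenolysis.

Step 2
Reactants: 2 3,4-bis(benzyloxy)-5-methoxybenzaldehyde; 3 allylboronic acid pinacol ester
Product: 5 (1S)-1-[3,4-bis(benzyloxy)-5-methoxyphenyl]but-3-en-1-ol, via pinacol borate ester 4 (not isolated)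
Conditions: (S)-3,3'-bis(2,4,6-triisopropylphenyl)-1,1'-binaphthyl-2,2'-diyl hydrogen phosphate (5 mol %), toluene, −30 °C; then aq. NaHCO3
Reagents that add atoms: none
Why: Chiral Brønsted acid catalysed allylboration of an aryl aldehyde through a closed chair-like six-membered transition state; the acid hydrogen-bonds to a boronate oxygen and shields one face, so the (S)-acid should send allyl to the Si face and set C1 as S. Aqueous work-up hydrolyses the B–O bond of 4.

Step 3
Reactants: 5 (1S)-1-[3,4-bis(benzyloxy)-5-methoxyphenyl]but-3-en-1-ol
Product: 6 {[(1S)-1-[3,4-bis(benzyloxy)-5-methoxyphenyl]but-3-en-1-yl]oxy}tri(propan-2-yl)silane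
Conditions: i-Pr3SiOTf, 2,6-lutidine, CH2Cl2, −78 to 0 °C
Reagents that add atoms: triisopropylsilyl trifluoromethanesulfonate, CC(C)[Si](OS(=O)(=O)C(F)(F)F)(C(C)C)C(C)C
Why: O-silylation of the secondary benzylic alcohol with a silyl triflate and a hindered base; the triisopropylsilyl group is chosen because it should not migrate to the C3 alkoxide in step 6 and it tolerates the oxidative cleavage and the acid catalyst of step 5.

Step 4
Reactants: 6 {[(1S)-1-[3,4-bis(benzyloxy)-5-methoxyphenyl]but-3-en-1-yl]oxy}tri(propan-2-yl)silane
Product: 8 (3S)-3-[3,4-bis(benzyloxy)-5-methoxyphenyl]-3-{[tri(propan-2-yl)silyl]oxy}propanal, via vicinal diol 7 (not isolated)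
Conditions: K2OsO4·2H2O (2 mol %), NaIO4 (4 equiv), 2,6-lutidine, 1,4-dioxane/H2O (3:1), rt
Reagents that add atoms: sodium periodate (oxygen relayed by the osmium catalyst), [Na+].[O-]I(=O)(=O)=O
Why: Lemieux–Johnson oxidation: catalytic dihydroxylation of the terminal alkene to 7 and periodate cleavage to the aldehyde, with lutidine to suppress over-oxidation; it is preferred to ozone because the electron-rich ring A and the benzyl ethers are left alone. The β-silyloxy aldehyde is carried on without chromatography to avoid β-elimination.

Step 5
Reactants: 8 (3S)-3-[3,4-bis(benzyloxy)-5-methoxyphenyl]-3-{[tri(propan-2-yl)silyl]oxy}propanal; 3 allylboronic acid pinacol ester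
Product: 10 (1S,3R)-1-[3,4-bis(benzyloxy)-5-methoxyphenyl]-1-{[tri(propan-2-yl)silyl]oxy}hex-5-en-3-ol, via pinacol borate ester 9 (not isolated)
Conditions: (R)-3,3'-bis(2,4,6-triisopropylphenyl)-1,1'-binaphthyl-2,2'-diyl hydrogen phosphate (10 mol %), toluene, −30 °C; then aq. NaHCO3
Reagents that add atoms: none
Why: The same catalytic allylboration, now with the (R)-acid so that allyl adds to the Re face and C3 becomes R, which is 1,3-anti to the C1 oxygen. The bulky non-chelating silyl ether exerts little substrate bias, so catalyst control should decide the new centre.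

Step 6
Reactants: 10 (1S,3R)-1-[3,4-bis(benzyloxy)-5-methoxyphenyl]-1-{[tri(propan-2-yl)silyl]oxy}hex-5-en-3-ol
Product: 11 {[(1S,3R)-3-(benzyloxy)-1-[3,4-bis(benzyloxy)-5-methoxyphenyl]hex-5-en-1-yl]oxy}tri(propan-2-yl)silane
Conditions: NaH, BnBr, Bu4NI (cat.), THF, 0 °C to rt
Reagents that add atoms: benzyl bromide, BrCc1ccccc1
Why: Williamson etherification of the C3 alkoxide; the C1 silyl ether is too hindered to migrate and nothing else in 10 is base-sensitive. The benzyl ether masks C3 through the ring closure and the organozinc chemistry.

Step 7
Reactants: 11 {[(1S,3R)-3-(benzyloxy)-1-[3,4-bis(benzyloxy)-5-methoxyphenyl]hex-5-en-1-yl]oxy}tri(propan-2-yl)silane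
Product: 12 (1S,3R)-3-(benzyloxy)-1-[3,4-bis(benzyloxy)-5-methoxyphenyl]hex-5-en-1-ol
Conditions: Bu4NF, THF, rt
Reagents that add atoms: none
Why: Fluoride-induced cleavage of the Si–O bond frees the C1 hydroxyl; benzyl ethers and the alkene are inert to fluoride.

Step 8
Reactants: 12 (1S,3R)-3-(benzyloxy)-1-[3,4-bis(benzyloxy)-5-methoxyphenyl]hex-5-en-1-ol
Product: 13 methyl 2-[(2R,4R,6S)-4-(benzyloxy)-6-[3,4-bis(benzyloxy)-5-methoxyphenyl]oxan-2-yl]acetate
Conditions: PdCl2 (10 mol %), CuCl2 (3 equiv), NaOAc (3 equiv), CO (1 atm), MeOH/MeCN (1:1), rt
Reagents that add atoms: carbon monoxide, [C-]#[O+]; methanol, CO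
Why: Divalent palladium binds the terminal C5=C6 alkene and the C1 hydroxyl adds to C5 from the face opposite the metal (anti oxypalladation), closing the oxane in a 6-exo-trig mode. The primary alkylpalladium at C6 then inserts CO and methanol cleaves the acylpalladium to the methyl ester, which forms C6–C7 and releases zerovalent palladium that CuCl2 returns to the divalent state. The closest known reaction type is the intramolecular alkoxycarbonylation of δ-hydroxy alkenes with PdCl2 and CuCl2 under CO in methanol, which is established for cis-2,6-disubstituted oxanes. The new C5 centre is controlled by the chair-like transition state in which the C1 aryl group and the C3 benzyloxy group are both equatorial, so the alkene arm also takes an equatorial site and C5 comes out cis to both; it is labelled R in 13 only because the ester arm outranks C4, and it is the arrangement that becomes 5S in 20. Regioselectivity (6-exo over 7-endo) follows from Markovnikov addition of oxygen to the internal alkene carbon. Chemoselectivity is secured because only the C1 oxygen is free, the C3 oxygen being a benzyl ether. NaOAc takes up the HCl released on reoxidation, which should protect the electron-rich benzylic alcohol from ionisation and keep C1 intact.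

Step 9
Reactants: 13 methyl 2-[(2R,4R,6S)-4-(benzyloxy)-6-[3,4-bis(benzyloxy)-5-methoxyphenyl]oxan-2-yl]acetate
Product: 14 2-[(2S,4R,6S)-4-(benzyloxy)-6-[3,4-bis(benzyloxy)-5-methoxyphenyl]oxan-2-yl]ethan-1-ol
Conditions: LiAlH4, THF, 0 °C
Reagents that add atoms: none
Why: Hydride reduction of the ester to the primary alcohol; ethers are inert, and fast reduction at 0 °C leaves no time for base-induced opening of the β-alkoxy ester.

Step 10
Reactants: 14 2-[(2S,4R,6S)-4-(benzyloxy)-6-[3,4-bis(benzyloxy)-5-methoxyphenyl]oxan-2-yl]ethan-1-ol
Product: 15 (2S,4R,6R)-4-(benzyloxy)-2-[3,4-bis(benzyloxy)-5-methoxyphenyl]-6-(2-iodoethyl)oxane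
Conditions: I2, PPh3, imidazole, CH2Cl2, 0 °C to rt
Reagents that add atoms: iodine, [I][I]
Why: Appel-type iodination; the alkoxyphosphonium ion of the primary alcohol is displaced by iodide (SN2) at C7, which is not a stereocentre.

Step 11
Reactants: 16 4-bromo-2-methoxyphenol
Product: 17 1-(benzyloxy)-4-bromo-2-methoxybenzene
Conditions: BnBr, K2CO3, DMF, 60 °C
Reagents that add atoms: benzyl bromide, BrCc1ccccc1
Why: Williamson ether synthesis; it removes the acidic phenol proton that would quench the organozinc reagent of step 12.

Step 12
Reactants: 15 (2S,4R,6R)-4-(benzyloxy)-2-[3,4-bis(benzyloxy)-5-methoxyphenyl]-6-(2-iodoethyl)oxane; 17 1-(benzyloxy)-4-bromo-2-methoxybenzene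
Product: 19 (2S,4R,6S)-4-(benzyloxy)-2-[3,4-bis(benzyloxy)-5-methoxyphenyl]-6-{2-[4-(benzyloxy)-3-methoxyphenyl]ethyl}oxane, via alkylzinc iodide 18 (not isolated)
Conditions: Zn dust, I2 (5 mol %), DMA, 40 °C; then 17, Pd(OAc)2 (3 mol %), 2-dicyclohexylphosphino-2',6'-dimethoxybiphenyl (6 mol %), THF/DMA, 50 °C
Reagents that add atoms: none
Why: Zinc inserts into the primary C–I bond and the alkylzinc iodide enters a Negishi coupling: oxidative addition of zerovalent palladium to the aryl bromide, transmetallation and reductive elimination form the C7–aryl bond. The bulky electron-rich biaryl phosphine speeds oxidative addition to the electron-rich bromide and reductive elimination ahead of β-hydride elimination; the oxygen at C5 is γ to zinc and cannot be expelled.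

Step 13
Reactants: 19 (2S,4R,6S)-4-(benzyloxy)-2-[3,4-bis(benzyloxy)-5-methoxyphenyl]-6-{2-[4-(benzyloxy)-3-methoxyphenyl]ethyl}oxane
Product: 20 5-[(2S,4R,6S)-4-hydroxy-6-[2-(4-hydroxy-3-methoxyphenyl)ethyl]oxan-2-yl]-3-methoxybenzene-1,2-diol
Conditions: H2 (1 atm), 10% Pd/C, EtOAc/MeOH (1:1), rt
Reagents that add atoms: none
Why: Catalytic hydrogenolysis of the three aryl benzyl ethers and the C3 benzyl ether under neutral conditions; the cyclic C1–O bond, although benzylic, should be cleaved much more slowly in the absence of acid, so the reaction is stopped as soon as the C3 ether is gone. No stereocentre is touched.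

Compound list

1 | 3,4-dihydroxy-5-methoxybenzaldehyde (5-hydroxyvanillin) | COc1cc(C=O)cc(O)c1O | starting material
2 | 3,4-bis(benzyloxy)-5-methoxybenzaldehyde | COc1cc(C=O)cc(OCc2ccccc2)c1OCc1ccccc1 | intermediate
3 | allylboronic acid pinacol ester (4,4,5,5-tetramethyl-2-(prop-2-en-1-yl)-1,3,2-dioxaborolane) | C=CCB1OC(C)(C)C(C)(C)O1 | starting material
4 | 2-{[(1S)-1-[3,4-bis(benzyloxy)-5-methoxyphenyl]but-3-en-1-yl]oxy}-4,4,5,5-tetramethyl-1,3,2-dioxaborolane | C=CC[C@@H](c1cc(OCc2ccccc2)c(OCc2ccccc2)c(OC)c1)OB1OC(C)(C)C(C)(C)O1 | intermediate (not isolated)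
5 | (1S)-1-[3,4-bis(benzyloxy)-5-methoxyphenyl]but-3-en-1-ol | C=CC[C@@H](c1cc(OCc2ccccc2)c(OCc2ccccc2)c(OC)c1)O | intermediate
6 | {[(1S)-1-[3,4-bis(benzyloxy)-5-methoxyphenyl]but-3-en-1-yl]oxy}tri(propan-2-yl)silane | C=CC[C@@H](c1cc(OCc2ccccc2)c(OCc2ccccc2)c(OC)c1)O[Si](C(C)C)(C(C)C)C(C)C | intermediate
7 | (4S)-4-[3,4-bis(benzyloxy)-5-methoxyphenyl]-4-{[tri(propan-2-yl)silyl]oxy}butane-1,2-diol, both C2 epimers | OCC(O)C[C@@H](c1cc(OCc2ccccc2)c(OCc2ccccc2)c(OC)c1)O[Si](C(C)C)(C(C)C)C(C)C | intermediate (not isolated)
8 | (3S)-3-[3,4-bis(benzyloxy)-5-methoxyphenyl]-3-{[tri(propan-2-yl)silyl]oxy}propanal | O=CC[C@@H](c1cc(OCc2ccccc2)c(OCc2ccccc2)c(OC)c1)O[Si](C(C)C)(C(C)C)C(C)C | intermediate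
9 | 2-{[(4R,6S)-6-[3,4-bis(benzyloxy)-5-methoxyphenyl]-6-{[tri(propan-2-yl)silyl]oxy}hex-1-en-4-yl]oxy}-4,4,5,5-tetramethyl-1,3,2-dioxaborolane | C=CC[C@@H](OB1OC(C)(C)C(C)(C)O1)C[C@@H](c1cc(OCc2ccccc2)c(OCc2ccccc2)c(OC)c1)O[Si](C(C)C)(C(C)C)C(C)C | intermediate (not isolated)
10 | (1S,3R)-1-[3,4-bis(benzyloxy)-5-methoxyphenyl]-1-{[tri(propan-2-yl)silyl]oxy}hex-5-en-3-ol | C=CC[C@@H](O)C[C@@H](c1cc(OCc2ccccc2)c(OCc2ccccc2)c(OC)c1)O[Si](C(C)C)(C(C)C)C(C)C | intermediate
11 | {[(1S,3R)-3-(benzyloxy)-1-[3,4-bis(benzyloxy)-5-methoxyphenyl]hex-5-en-1-yl]oxy}tri(propan-2-yl)silane | C=CC[C@@H](OCc1ccccc1)C[C@@H](c1cc(OCc2ccccc2)c(OCc2ccccc2)c(OC)c1)O[Si](C(C)C)(C(C)C)C(C)C | intermediate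
12 | (1S,3R)-3-(benzyloxy)-1-[3,4-bis(benzyloxy)-5-methoxyphenyl]hex-5-en-1-ol | C=CC[C@@H](OCc1ccccc1)C[C@@H](c1cc(OCc2ccccc2)c(OCc2ccccc2)c(OC)c1)O | intermediate
13 | methyl 2-[(2R,4R,6S)-4-(benzyloxy)-6-[3,4-bis(benzyloxy)-5-methoxyphenyl]oxan-2-yl]acetate (all-cis) | COC(=O)C[C@H]1C[C@@H](OCc2ccccc2)C[C@@H](c2cc(OCc3ccccc3)c(OCc3ccccc3)c(OC)c2)O1 | intermediate
14 | 2-[(2S,4R,6S)-4-(benzyloxy)-6-[3,4-bis(benzyloxy)-5-methoxyphenyl]oxan-2-yl]ethan-1-ol | OCC[C@H]1C[C@@H](OCc2ccccc2)C[C@@H](c2cc(OCc3ccccc3)c(OCc3ccccc3)c(OC)c2)O1 | intermediate
15 | (2S,4R,6R)-4-(benzyloxy)-2-[3,4-bis(benzyloxy)-5-methoxyphenyl]-6-(2-iodoethyl)oxane | ICC[C@H]1C[C@@H](OCc2ccccc2)C[C@@H](c2cc(OCc3ccccc3)c(OCc3ccccc3)c(OC)c2)O1 | intermediate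
16 | 4-bromo-2-methoxyphenol | COc1cc(Br)ccc1O | starting material
17 | 1-(benzyloxy)-4-bromo-2-methoxybenzene | COc1cc(Br)ccc1OCc1ccccc1 | intermediate
18 | {2-[(2R,4R,6S)-4-(benzyloxy)-6-[3,4-bis(benzyloxy)-5-methoxyphenyl]oxan-2-yl]ethyl}(iodo)zinc | I[Zn]CC[C@H]1C[C@@H](OCc2ccccc2)C[C@@H](c2cc(OCc3ccccc3)c(OCc3ccccc3)c(OC)c2)O1 | intermediate (not isolated)
19 | (2S,4R,6S)-4-(benzyloxy)-2-[3,4-bis(benzyloxy)-5-methoxyphenyl]-6-{2-[4-(benzyloxy)-3-methoxyphenyl]ethyl}oxane | COc1cc(CC[C@H]2C[C@@H](OCc3ccccc3)C[C@@H](c3cc(OCc4ccccc4)c(OCc4ccccc4)c(OC)c3)O2)ccc1OCc1ccccc1 | intermediate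
20 | 5-[(2S,4R,6S)-4-hydroxy-6-[2-(4-hydroxy-3-methoxyphenyl)ethyl]oxan-2-yl]-3-methoxybenzene-1,2-diol | COc1cc(CC[C@H]2C[C@@H](O)C[C@@H](c3cc(O)c(O)c(OC)c3)O2)ccc1O | target

Total step count: 13. Longest linear sequence: 12 steps (steps 1 to 10, 12 and 13); step 11 is a one-step branch.

Steps least certain to work

Step 8 (key step). The most likely failure is acid-induced ionisation of the electron-rich benzylic C1 alcohol (solvolysis by methanol or loss of configuration) if the HCl formed on reoxidation outruns the acetate buffer. A slow cyclisation would also leave room for alkene isomerisation or Wacker-type oxidation by adventitious water. Fallback: setting out from 12, cross-metathesis with methyl acrylate (second-generation Hoveyda–Grubbs catalyst, CH2Cl2, 40 °C) would give methyl (2E,5R,7S)-5-(benzyloxy)-7-[3,4-bis(benzyloxy)-5-methoxyphenyl]-7-hydroxyhept-2-enoate F1. Intramolecular oxa-Michael addition of the C1 alkoxide under equilibrating conditions (DBU, toluene, 80 °C) should then close the same oxane with the C5 arm equatorial, coming back to the route at 13. This replaces the metal-mediated oxidative closure by a conjugate addition under thermodynamic control and avoids acid and CO.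

Step 5. The risk is poor facial selectivity if the catalyst has to override the resident C1 centre, together with β-elimination of the silyloxy group from aldehyde 8 before it reacts. The 1,3-anti relationship should be confirmed before going on. Fallback: setting out from 8, the allylboration is accepted as it comes (or run with an achiral acid catalyst), and 10 is separated from its C3 epimer, (1S,3S)-1-[3,4-bis(benzyloxy)-5-methoxyphenyl]-1-{[tri(propan-2-yl)silyl]oxy}hex-5-en-3-ol F2. F2 is then inverted by a Mitsunobu reaction (4-nitrobenzoic acid, PPh3, diisopropyl azodicarboxylate, THF, 0 °C) to (1S,3R)-1-[3,4-bis(benzyloxy)-5-methoxyphenyl]-1-{[tri(propan-2-yl)silyl]oxy}hex-5-en-3-yl 4-nitrobenzoate F3, and methanolysis (K2CO3, MeOH) returns to the route at 10. Stereochemical correction by SN2 inversion thus replaces facial control.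

Step 12. Zinc insertion may stall or the alkylzinc may be protonated by traces of water. Homocoupling, and β-hydride elimination to the vinyl oxane if oxidative addition to the electron-rich aryl bromide is slow, are the other failure modes. Fallback: setting out from 14, Appel bromination (CBr4, PPh3, CH2Cl2, 0 °C) would give (2S,4R,6R)-4-(benzyloxy)-2-[3,4-bis(benzyloxy)-5-methoxyphenyl]-6-(2-bromoethyl)oxane F4. A nickel-catalysed reductive cross-electrophile coupling of F4 with 17 (NiI2, 4,4'-di-tert-butyl-2,2'-bipyridine, NaI, pyridine, Zn dust, 1,3-dimethyltetrahydropyrimidin-2(1H)-one, 60 °C) then joins the two bromides directly and comes back at 19. No organometallic reagent is preformed.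

Step 13. The risk is over-reduction: hydrogenolysis of the benzylic C1–O ring bond while the slower aliphatic C3 benzyl ether is still being removed. Air oxidation of the liberated catechol during work-up is a second hazard, so filtration and concentration are done under inert gas. Fallback: setting out from 19, non-reductive debenzylation with BCl3 and pentamethylbenzene as benzyl-cation scavenger (CH2Cl2, −78 °C, methanol quench) should remove all four benzyl groups and come back at 20. The methyl ethers are stable at this temperature, and once the para oxygen of ring A is bound to boron it is a poor donor, which disfavours ionisation at C1. This fallback makes no compound outside the list (F0).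

Further compounds

F1 | step 8 | methyl (2E,5R,7S)-5-(benzyloxy)-7-[3,4-bis(benzyloxy)-5-methoxyphenyl]-7-hydroxyhept-2-enoate | COC(=O)/C=C/C[C@@H](OCc1ccccc1)C[C@@H](c1cc(OCc2ccccc2)c(OCc2ccccc2)c(OC)c1)O
F2 | step 5 | (1S,3S)-1-[3,4-bis(benzyloxy)-5-methoxyphenyl]-1-{[tri(propan-2-yl)silyl]oxy}hex-5-en-3-ol | C=CC[C@H](O)C[C@@H](c1cc(OCc2ccccc2)c(OCc2ccccc2)c(OC)c1)O[Si](C(C)C)(C(C)C)C(C)C
F3 | step 5 | (1S,3R)-1-[3,4-bis(benzyloxy)-5-methoxyphenyl]-1-{[tri(propan-2-yl)silyl]oxy}hex-5-en-3-yl 4-nitrobenzoate | C=CC[C@@H](OC(=O)c1ccc(cc1)[N+](=O)[O-])C[C@@H](c1cc(OCc2ccccc2)c(OCc2ccccc2)c(OC)c1)O[Si](C(C)C)(C(C)C)C(C)C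
F4 | step 12 | (2S,4R,6R)-4-(benzyloxy)-2-[3,4-bis(benzyloxy)-5-methoxyphenyl]-6-(2-bromoethyl)oxane | BrCC[C@H]1C[C@@H](OCc2ccccc2)C[C@@H](c2cc(OCc3ccccc3)c(OCc3ccccc3)c(OC)c2)O1
F0 | step 13 | none | none
A1 | alternative 1 | (4R,6S)-6-(chloromethyl)oxane-2,4-diol, anomeric mixture | ClC[C@@H]1C[C@@H](O)CC(O)O1
A2 | alternative 1 | chloroacetaldehyde | ClCC=O
A3 | alternative 1 | acetaldehyde | CC=O
A4 | alternative 2 | tert-butyl{[(1S)-1-[3,4-bis(benzyloxy)-5-methoxyphenyl]-2-{2-[(2R)-4-[4-(benzyloxy)-3-methoxyphenyl]-2-hydroxybutyl]-1,3-dithian-2-yl}ethyl]oxy}dimethylsilane | COc1cc(CC[C@@H](O)CC2(SCCCS2)C[C@@H](c2cc(OCc3ccccc3)c(OCc3ccccc3)c(OC)c2)O[Si](C)(C)C(C)(C)C)ccc1OCc1ccccc1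
A5 | alternative 2 | (2R)-2-[3,4-bis(benzyloxy)-5-methoxyphenyl]oxirane | C1[C@@H](c2cc(OCc3ccccc3)c(OCc3ccccc3)c(OC)c2)O1
A6 | alternative 2 | (2R)-2-{2-[4-(benzyloxy)-3-methoxyphenyl]ethyl}oxirane | COc1cc(CC[C@@H]2CO2)ccc1OCc1ccccc1
A7 | alternative 2 | tert-butyl(1,3-dithian-2-yl)dimethylsilane | CC(C)(C)[Si](C)(C)C1SCCCS1
A8 | alternative 3 | cis-fused bicyclic siloxane: oxane with ring A (3,4-bis(benzyloxy)-5-methoxyphenyl) at C1, bridged from the C3 oxygen through SiMe2 to C6, which carries the exocyclic 4-(benzyloxy)-3-methoxybenzylidene group (alkene geometry mixed) | COc1cc(C=C3[C@H]2C[C@@H](O[Si]3(C)C)C[C@@H](c4cc(OCc5ccccc5)c(OCc5ccccc5)c(OC)c4)O2)ccc1OCc1ccccc1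
A9 | alternative 3 | {[(2S,4S)-2-[3,4-bis(benzyloxy)-5-methoxyphenyl]-6-(phenylselanyl)oxan-4-yl]oxy}{[4-(benzyloxy)-3-methoxyphenyl]ethynyl}dimethylsilane, both epimers at the selenium-bearing carbon | c1ccccc1[Se]C1C[C@@H](O[Si](C)(C)C#Cc2ccc(OCc3ccccc3)c(OC)c2)C[C@@H](c2cc(OCc3ccccc3)c(OCc3ccccc3)c(OC)c2)O1
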